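(The numbers in the tables were generated by integration with made-up constants, and the scatter is random.)

I followed the substrate left, not the product made.

all flasks: substrate 0.25 M; partner 1.25 M
- autumn: free catalyst 0.60 mM; run made earlier
- noon: free catalyst 2.4 mM; run made earlier
- flask: free catalyst 1.2 mM

- autumn (time / min: product / %, substrate / %): 0.667: 3.9, 96.0; 1.33: 7.9, 91.8; 2.00: 11.3, 88.0; 3.00: 16.9, 83.2; 4.00: 22.0, 77.8; 5.00: 26.1, 73.9
- noon (time / min: product / %, substrate / %): 0.417: 9.4, 89.7; 0.667: 15.3, 84.1; 0.833: 19.1, 80.3; 1.33: 29.0, 70.4; 2.00: 41.6, 58.4; 3.00: 56.6, 42.8; 5.00: 78.0, 21.5

(readings scatter by 0.3 percentage points)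

- factor on the rate of making product when 50 % of the substrate are converted if free catalyst is charged twice over
- factor on the rate when 50 % of the substrate are converted if free catalyst is charged at 12 mM instead

At the start, the slopes of the logarithm of the fraction left in the two earlier runs stood 4.26 times apart, which within the scatter was the ratio of charges, 4.00. Further down they parted. The autumn run stopped with 73.9 % left at 5.00 min, and the noon run passed that level at 1.15 min, so equal conversion took 4.36 times as long in autumn, a reading above the charge ratio.

I read this through the suspects. Catalyst intermediate A goes on with partner towards product or with substrate to spent catalyst, and that split, a selectivity factor, contains no catalyst concentration. With substrate and partner charged alike, equal conversion should therefore cost equal millimoles per litre of catalyst, and the rate at that conversion should follow the charge minus that loss. The autumn comparison gave a mean loss of 0.0643 mM over its stretch. Taken in proportion to substrate converted, this reached 0.246 mM at 50 % conversion, a point the noon run crossed between 2.00 min and 3.00 min. That is the toll, my estimate of the catalyst lost by a given conversion at these charges of substrate and partner.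

Dividing charge minus toll by the same for the flask, I reckoned 2.26 for the doubled charge and 12.3 for 12 mM. The forecast gave 2.03 and 10, holding that “at fixed conversion the rate scales with load”, so my figures stood higher.

The flask gave 2.20 and 11.9.

    partner + catalyst intermediate A ⇌ catalyst intermediate B (K = 1.10 L mol⁻¹, k = 0.873 L mol⁻¹ s⁻¹)
    substrate + free catalyst → catalyst intermediate A (k = 3.62 L mol⁻¹ s⁻¹)
    substrate + catalyst intermediate A → spent catalyst (k = 0.00775 L mol⁻¹ s⁻¹)
    catalyst intermediate B → free catalyst + product (k = 6.52 s⁻¹)

When the flask reached 50 % conversion, at 5.30 min, spent catalyst was 16.2 % of its catalyst, or 0.194 mM. The toll I had estimated from the earlier runs, 0.246 mM, stood above that amount by 0.0524 mM.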